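The route cuts the pyrrole N1–C5 bond and adds back one nitrogen. C2–C3–C4–C5 of the 3,4-diarylpyrrole, with its two quinolin-5-yl groups and hydrogen at C2 and C5, is taken from C3–C4–C5–C6 of a 1,2-diazine that carries removable esters at C3 and C6. Zinc in acetic acid excises one diazine nitrogen and contracts the six-membered ring to the pyrrole in one operation. The precursor, a 4,5-bis(7,8-dimethoxyquinolin-5-yl)pyridazine-3,6-dicarboxylate, comes from a diarylalkyne and a tetrazine diester. N-Alkylation, amination with (S)-3-methylazecane (built from a chiral bromo alcohol by a sulfonamide ring closure), decarboxylation and demethylation finish the target.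

Key step: step 5

Remark: the saturated ring is the ten-membered 3-methylazecane with (S) configuration at C3. The four phenols are carried as methyl ethers and the two pyrrole α-carbons as methyl esters, which survive hot sulfuric acid, zinc/acetic acid and hot alkali.
Remark: compounds with two neighbouring quinolin-5-yl groups may exist as slowly interconverting syn and anti rotamers. They are carried as mixtures, since the target has no fixed axis.

Step 1
Reactants: 1 2,3-dimethoxyaniline; 2 glycerol
Product: 4 7,8-dimethoxyquinoline, via 7,8-dimethoxy-1,2-dihydroquinoline 3 (not isolated)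
Conditions: conc. H2SO4, 3-O2NC6H4SO3Na, FeSO4·7H2O, H3BO3, 135 °C
Reagents that add atoms: none
Why: Skraup quinoline synthesis, in which glycerol dehydrates to acrolein, the aniline adds in conjugate fashion, the ring closes at the only free ortho position of the aniline and the nitroarene oxidises dihydroquinoline 3, so the 7,8-dimethoxy pattern should arise without a regiochemical choice.

Step 2
Reactants: 4 7,8-dimethoxyquinoline
Product: 5 5-iodo-7,8-dimethoxyquinoline
Conditions: NIS (1.05 equiv), TFA, 0 °C to rt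
Reagents that add atoms: N-iodosuccinimide, O=C1CCC(=O)N1I
Why: Electrophilic aromatic iodination, expected at C5 because this carbon is para to the C8 methoxy group and an α-position of the carbocyclic ring, whereas C6 is activated only by one ortho methoxy group and the protonated pyridine ring is inert.

Step 3
Reactants: 5 5-iodo-7,8-dimethoxyquinoline (2 equiv); 6 ethynyltrimethylsilane
Product: 9 1,2-bis(7,8-dimethoxyquinolin-5-yl)ethyne, via silylalkynyl quinoline 7 (not isolated), via 5-ethynylquinoline 8 (not isolated)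
Conditions: PdCl2(PPh3)2 (5 mol %), CuI (10 mol %), DBU (6 equiv), H2O (0.4 equiv), MeCN, 60 °C, Ar
Reagents that add atoms: none
Why: One-pot twofold Sonogashira coupling, in which the first coupling gives silylalkyne 7, DBU and a little water unmask terminal alkyne 8 in the flask, and 8 couples with the second equivalent of 5 before it can accumulate and homocouple.

Step 4
Reactants: 9 1,2-bis(7,8-dimethoxyquinolin-5-yl)ethyne; 10 dimethyl 1,2,4,5-tetrazine-3,6-dicarboxylate
Product: 12 dimethyl 4,5-bis(7,8-dimethoxyquinolin-5-yl)pyridazine-3,6-dicarboxylate, via tetraazabicyclooctatriene adduct 11 (not isolated)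
Conditions: 10 (2 equiv in two portions), dry mesitylene, 140 °C, Ar
Reagents that add atoms: none
Why: Inverse-electron-demand Diels–Alder reaction of the electron-poor tetrazine with the alkyne, whose aryl groups each place a methoxy group para to the alkyne carbon, followed by retro-Diels–Alder loss of N2 from bicycle 11, should give the aromatic diazine without a separate oxidation.

Step 5
Reactants: 12 dimethyl 4,5-bis(7,8-dimethoxyquinolin-5-yl)pyridazine-3,6-dicarboxylate
Product: 16 dimethyl 3,4-bis(7,8-dimethoxyquinolin-5-yl)-1H-pyrrole-2,5-dicarboxylate, via 1,4-dihydropyridazine diester 13 (not isolated), via open-chain enamine imine 14 (not isolated), via 2-aminopyrroline aminal 15 (not isolated)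
Conditions: Zn dust (15 equiv), AcOH, rt; filtration, aq NH3/EDTA work-up
Reagents that add atoms: none
Why: Zinc transfers two electrons and two protons to the diazine to give 1,4-dihydrodiazine 13, and a second two-electron reduction breaks the weak N–N bond to enamine imine 14. The enamine nitrogen then adds to the imine carbon four atoms away in a 5-exo-trig closure to give aminal 15, and loss of ammonia aromatises the ring, so the N1–C5 bond and the pyrrole ring form in one flask. The closest known reaction type is the zinc/acetic acid ring contraction of 4,5-diaryl-1,2-diazine-3,6-dicarboxylates to 3,4-diarylpyrrole-2,5-dicarboxylates. No stereocentre is formed, and the twofold symmetry of 12 makes it irrelevant which nitrogen is lost. The step needs chemoselectivity for the diazine over the quinolines and the esters, which the two ester groups on the diazine secure by making it far easier to reduce than a quinolinium ion at room temperature.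

Step 6
Reactants: 16 dimethyl 3,4-bis(7,8-dimethoxyquinolin-5-yl)-1H-pyrrole-2,5-dicarboxylate; 17 1-bromo-3-chloropropane
Product: 18 dimethyl 1-(3-chloropropyl)-3,4-bis(7,8-dimethoxyquinolin-5-yl)-1H-pyrrole-2,5-dicarboxylate
Conditions: 17 (3 equiv), K2CO3, DMF, 50 °C
Reagents that add atoms: none
Why: SN2 N-alkylation of the acidic pyrrole N–H (flanked by two esters) as its potassium salt at the bromide end of 17, bromide being much the better leaving group, while the quinoline nitrogens, shielded by the peri methoxy groups, should not compete.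

Step 7
Reactants: 19 (R)-3-bromo-2-methylpropan-1-ol; 20 (6-bromohexyloxy)(tert-butyl)dimethylsilane
Product: 22 (S)-9-[(tert-butyldimethylsilyl)oxy]-2-methylnonan-1-ol, via Grignard reagent 21 (not isolated)
Conditions: 20, Mg, THF, 40 °C; then 19 (0.43 equiv), Li2CuCl4 (3 mol %), NMP, THF, −20 °C to rt
Reagents that add atoms: none
Why: Kochi-type copper-catalysed sp3–sp3 cross-coupling of a Grignard reagent with a primary alkyl bromide, in which the first equivalent of 21 turns the hydroxyl group into its magnesium alkoxide and the stereocentre, not being at the reacting carbon, is carried over from 19 unchanged (the descriptor changes from R to S only through the CIP priorities).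

Step 8
Reactants: 22 (S)-9-[(tert-butyldimethylsilyl)oxy]-2-methylnonan-1-ol; 23 tert-butyl [(2-nitrophenyl)sulfonyl]carbamate
Product: 24 tert-butyl (S)-{9-[(tert-butyldimethylsilyl)oxy]-2-methylnonyl}[(2-nitrophenyl)sulfonyl]carbamate
Conditions: PPh3, DIAD, THF, 0 °C to rt
Reagents that add atoms: none
Why: Mitsunobu N-alkylation of the acidic N-Boc sulfonamide by the primary alcohol, which installs the nitrogen as a singly alkylated, doubly protected amine without touching the stereocentre.

Step 9
Reactants: 24 tert-butyl (S)-{9-[(tert-butyldimethylsilyl)oxy]-2-methylnonyl}[(2-nitrophenyl)sulfonyl]carbamate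
Product: 25 (S)-N-(9-hydroxy-2-methylnonyl)-2-nitrobenzenesulfonamide
Conditions: HCl (from AcCl), MeOH, rt to 40 °C
Reagents that add atoms: none
Why: Acidolysis, in which methanolic HCl should cleave the primary silyl ether and the tert-butyl carbamate in one operation while the 2-nitrobenzenesulfonamide is stable to acid.

Step 10
Reactants: 25 (S)-N-(9-hydroxy-2-methylnonyl)-2-nitrobenzenesulfonamide
Product: 26 (S)-3-methyl-1-[(2-nitrophenyl)sulfonyl]azecane
Conditions: PPh3, DIAD, toluene/THF, rt, slow addition of 25 (final 0.01 M)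
Reagents that add atoms: none
Why: Intramolecular Mitsunobu N-alkylation of the acidic 2-nitrobenzenesulfonamide at the unbranched primary carbinol, a closure established for eight- to ten-membered cyclic amines because the sulfonamide anion is a non-basic nucleophile, with slow addition to hold back dimer formation.

Step 11
Reactants: 26 (S)-3-methyl-1-[(2-nitrophenyl)sulfonyl]azecane
Product: 27 (S)-3-methylazecane
Conditions: PhSH, K2CO3, DMF, rt; acid/base extraction
Reagents that add atoms: none
Why: Thiolate cleavage of the 2-nitrobenzenesulfonamide by nucleophilic aromatic substitution (Meisenheimer adduct, loss of SO2) should free the secondary amine under conditions that cannot affect the remote stereocentre.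

Step 12
Reactants: 18 dimethyl 1-(3-chloropropyl)-3,4-bis(7,8-dimethoxyquinolin-5-yl)-1H-pyrrole-2,5-dicarboxylate; 27 (S)-3-methylazecane
Product: 29 dimethyl 3,4-bis(7,8-dimethoxyquinolin-5-yl)-1-{3-[(S)-3-methylazecan-1-yl]propyl}-1H-pyrrole-2,5-dicarboxylate, via 3-iodopropyl pyrrole 28 (not isolated)
Conditions: 27 (1.5 equiv), KI (0.2 equiv), K2CO3, MeCN, 80 °C
Reagents that add atoms: none
Why: SN2 amination of the primary chloride by the secondary amine under iodide catalysis (Finkelstein exchange to iodide 28 in the flask), in which the hindered amine should not attack the methyl esters.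

Step 13
Reactants: 29 dimethyl 3,4-bis(7,8-dimethoxyquinolin-5-yl)-1-{3-[(S)-3-methylazecan-1-yl]propyl}-1H-pyrrole-2,5-dicarboxylate
Product: 31 5,5'-(1-{3-[(S)-3-methylazecan-1-yl]propyl}-1H-pyrrole-3,4-diyl)bis(7,8-dimethoxyquinoline), via pyrrole-2,5-dicarboxylic acid 30 (not isolated)
Conditions: NaOH, EtOH/H2O, 85 °C; AcOH to pH 6, concentrate; then HOCH2CH2NH2, 175 °C, Ar
Reagents that add atoms: none
Why: Saponification followed by thermal protodecarboxylation of the pyrrole-2,5-dicarboxylic acid (ipso protonation at each α-carbon and loss of CO2), the standard way to free both α-positions of 3,4-diarylpyrroles, which the methyl ethers, the quinolines and the tertiary amine should survive.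

Step 14
Reactants: 31 5,5'-(1-{3-[(S)-3-methylazecan-1-yl]propyl}-1H-pyrrole-3,4-diyl)bis(7,8-dimethoxyquinoline)
Product: 32 5,5'-(1-{3-[(S)-3-methylazecan-1-yl]propyl}-1H-pyrrole-3,4-diyl)bis(quinoline-7,8-diol)
Conditions: BBr3 (12 equiv), CH2Cl2, −78 °C to rt; then degassed H2O, NaHCO3 to pH 7, Ar
Reagents that add atoms: none
Why: Lewis acid ether cleavage, in which BBr3, used in excess over the three basic nitrogens, binds each methoxy oxygen and bromide removes the methyl group by SN2, so that aqueous work-up under argon should release the four air-sensitive phenols.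

Compound list
1 | 2,3-dimethoxyaniline | COc1cccc(N)c1OC | starting material
2 | glycerol | OCC(O)CO | starting material
3 | 7,8-dimethoxy-1,2-dihydroquinoline | COc1ccc2c(c1OC)NCC=C2 | intermediate
4 | 7,8-dimethoxyquinoline | COc1ccc2cccnc2c1OC | intermediate
5 | 5-iodo-7,8-dimethoxyquinoline | COc1cc(I)c2cccnc2c1OC | intermediate
6 | ethynyltrimethylsilane | C#C[Si](C)(C)C | starting material
7 | 7,8-dimethoxy-5-[(trimethylsilyl)ethynyl]quinoline | COc1cc(C#C[Si](C)(C)C)c2cccnc2c1OC | intermediate
8 | 5-ethynyl-7,8-dimethoxyquinoline | COc1cc(C#C)c2cccnc2c1OC | intermediate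
9 | 1,2-bis(7,8-dimethoxyquinolin-5-yl)ethyne | COc1cc(C#Cc2cc(OC)c(OC)c3ncccc23)c2cccnc2c1OC | intermediate
10 | dimethyl 1,2,4,5-tetrazine-3,6-dicarboxylate | COC(=O)c1nnc(C(=O)OC)nn1 | starting material
11 | dimethyl 7,8-bis(7,8-dimethoxyquinolin-5-yl)-2,3,5,6-tetraazabicyclo[2.2.2]octa-2,5,7-triene-1,4-dicarboxylate | COC(=O)C12N=NC(N=N1)(C(=O)OC)C(c3cc(OC)c(OC)c4ncccc34)=C2c5cc(OC)c(OC)c6ncccc56 | intermediate
12 | dimethyl 4,5-bis(7,8-dimethoxyquinolin-5-yl)pyridazine-3,6-dicarboxylate | COC(=O)c1nnc(C(=O)OC)c(-c2cc(OC)c(OC)c3ncccc23)c1-c4cc(OC)c(OC)c5ncccc45 | intermediate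
13 | dimethyl 4,5-bis(7,8-dimethoxyquinolin-5-yl)-1,4-dihydropyridazine-3,6-dicarboxylate | COC(=O)C1=NNC(C(=O)OC)=C(c2cc(OC)c(OC)c3ncccc23)C1c4cc(OC)c(OC)c5ncccc45 | intermediate
14 | dimethyl 2-amino-5-imino-3,4-bis(7,8-dimethoxyquinolin-5-yl)hex-2-enedioate | COC(=O)C(N)=C(c1cc(OC)c(OC)c2ncccc12)C(c3cc(OC)c(OC)c4ncccc34)C(=N)C(=O)OC | intermediate
15 | dimethyl 2-amino-3,4-bis(7,8-dimethoxyquinolin-5-yl)-2,3-dihydro-1H-pyrrole-2,5-dicarboxylate | COC(=O)C1=C(c2cc(OC)c(OC)c3ncccc23)C(c4cc(OC)c(OC)c5ncccc45)C(N)(C(=O)OC)N1 | intermediate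
16 | dimethyl 3,4-bis(7,8-dimethoxyquinolin-5-yl)-1H-pyrrole-2,5-dicarboxylate | COC(=O)c1[nH]c(C(=O)OC)c(-c2cc(OC)c(OC)c3ncccc23)c1-c4cc(OC)c(OC)c5ncccc45 | intermediate
17 | 1-bromo-3-chloropropane | ClCCCBr | starting material
18 | dimethyl 1-(3-chloropropyl)-3,4-bis(7,8-dimethoxyquinolin-5-yl)-1H-pyrrole-2,5-dicarboxylate | COC(=O)c1n(CCCCl)c(C(=O)OC)c(-c2cc(OC)c(OC)c3ncccc23)c1-c4cc(OC)c(OC)c5ncccc45 | intermediate
19 | (R)-3-bromo-2-methylpropan-1-ol | OC[C@@H](C)CBr | starting material
20 | (6-bromohexyloxy)(tert-butyl)dimethylsilane | CC(C)(C)[Si](C)(C)OCCCCCCBr | starting material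
21 | {6-[(tert-butyldimethylsilyl)oxy]hexyl}magnesium bromide | CC(C)(C)[Si](C)(C)OCCCCCC[Mg]Br | intermediate
22 | (S)-9-[(tert-butyldimethylsilyl)oxy]-2-methylnonan-1-ol | OC[C@@H](C)CCCCCCCO[Si](C)(C)C(C)(C)C | intermediate
23 | tert-butyl [(2-nitrophenyl)sulfonyl]carbamate | CC(C)(C)OC(=O)NS(=O)(=O)c1ccccc1[N+](=O)[O-] | starting material
24 | tert-butyl (S)-{9-[(tert-butyldimethylsilyl)oxy]-2-methylnonyl}[(2-nitrophenyl)sulfonyl]carbamate | CC(C)(C)OC(=O)N(C[C@@H](C)CCCCCCCO[Si](C)(C)C(C)(C)C)S(=O)(=O)c1ccccc1[N+](=O)[O-] | intermediate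
25 | (S)-N-(9-hydroxy-2-methylnonyl)-2-nitrobenzenesulfonamide | O=S(=O)(NC[C@@H](C)CCCCCCCO)c1ccccc1[N+](=O)[O-] | intermediate
26 | (S)-3-methyl-1-[(2-nitrophenyl)sulfonyl]azecane | C[C@H]1CCCCCCCN(C1)S(=O)(=O)c2ccccc2[N+](=O)[O-] | intermediate
27 | (S)-3-methylazecane | C[C@H]1CCCCCCCNC1 | intermediate
28 | dimethyl 3,4-bis(7,8-dimethoxyquinolin-5-yl)-1-(3-iodopropyl)-1H-pyrrole-2,5-dicarboxylate | COC(=O)c1n(CCCI)c(C(=O)OC)c(-c2cc(OC)c(OC)c3ncccc23)c1-c4cc(OC)c(OC)c5ncccc45 | intermediate
29 | dimethyl 3,4-bis(7,8-dimethoxyquinolin-5-yl)-1-{3-[(S)-3-methylazecan-1-yl]propyl}-1H-pyrrole-2,5-dicarboxylate | C[C@H]1CCCCCCCN(CCCn2c(C(=O)OC)c(-c3cc(OC)c(OC)c4ncccc34)c(-c3cc(OC)c(OC)c4ncccc34)c2C(=O)OC)C1 | intermediate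
30 | 3,4-bis(7,8-dimethoxyquinolin-5-yl)-1-{3-[(S)-3-methylazecan-1-yl]propyl}-1H-pyrrole-2,5-dicarboxylic acid | C[C@H]1CCCCCCCN(CCCn2c(C(=O)O)c(-c3cc(OC)c(OC)c4ncccc34)c(-c3cc(OC)c(OC)c4ncccc34)c2C(=O)O)C1 | intermediate
31 | 5,5'-(1-{3-[(S)-3-methylazecan-1-yl]propyl}-1H-pyrrole-3,4-diyl)bis(7,8-dimethoxyquinoline) | C[C@H]1CCCCCCCN(CCCn2cc(-c3cc(OC)c(OC)c4ncccc34)c(-c3cc(OC)c(OC)c4ncccc34)c2)C1 | intermediate
32 | 5,5'-(1-{3-[(S)-3-methylazecan-1-yl]propyl}-1H-pyrrole-3,4-diyl)bis(quinoline-7,8-diol) | C[C@H]1CCCCCCCN(CCCn2cc(-c3cc(O)c(O)c4ncccc34)c(-c3cc(O)c(O)c4ncccc34)c2)C1 | target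

Total step count: 14.
Longest linear sequence: 9 steps (steps 1 to 6, then 12 to 14). The amine branch (steps 7 to 11) joins at step 12.

Steps most likely to fail

Step 5, the ring contraction. The reduction may stall after the first two-electron stage, because the two peri-hindered quinolinyl groups slow the closure onto the imine carbon. Zinc ions may also be held by the 8-alkoxyquinoline units, so that material is lost on work-up. The fallback builds the same pyrrole diester by cross-coupling and sets out from 5. Miyaura borylation of 5 (B2pin2, PdCl2(dppf), KOAc, dioxane, 90 °C) should give 7,8-dimethoxy-5-(4,4,5,5-tetramethyl-1,3,2-dioxaborolan-2-yl)quinoline F1. Commercial dimethyl 1H-pyrrole-2,5-dicarboxylate is brominated at both β-positions (NBS, DMF) to dimethyl 3,4-dibromo-1H-pyrrole-2,5-dicarboxylate F2. Twofold Suzuki–Miyaura coupling of F2 with F1 (Pd(OAc)2/SPhos, K3PO4, toluene/H2O, 100 °C) should then give 16, where the route is rejoined at step 6.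

Step 10, the ten-membered ring closure. Intermolecular alkylation to dimers and oligomers may outrun the closure, which is disfavoured by entropy and transannular strain. The fallback closes the ring at a carbon–carbon bond and sets out from 19. Copper-catalysed coupling of 19 with but-3-enylmagnesium bromide (Li2CuCl4, THF) should give (S)-2-methylhept-6-en-1-ol F3. But-3-en-1-amine and 2-nitrobenzenesulfonyl chloride (Et3N, CH2Cl2) give N-(but-3-en-1-yl)-2-nitrobenzenesulfonamide F4. Mitsunobu alkylation of F4 with F3 (PPh3, DIAD) should give the diene (S)-N-(but-3-en-1-yl)-N-(2-methylhept-6-en-1-yl)-2-nitrobenzenesulfonamide F5. Ring-closing metathesis with the second-generation Grubbs catalyst in dilute refluxing CH2Cl2 should give (S)-3-methyl-1-[(2-nitrophenyl)sulfonyl]-1,2,3,4,5,6,9,10-octahydroazecine F6 as an alkene mixture. Diimide reduction (TsNHNH2, NaOAc, aqueous DME, reflux), which spares the nitro group, should then give 26, where the route is rejoined at step 11.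

Step 4, the cycloaddition. Addition of the hindered and only moderately electron-rich alkyne may be slower than thermal decomposition of the tetrazine. The fallback replaces the alkyne by a far more reactive enamine dienophile and sets out from 9. Acid-assisted gold-catalysed hydration of the symmetrical alkyne (Ph3PAuCl/AgOTf, TfOH, dioxane/H2O, 80 °C) should give the single ketone 1,2-bis(7,8-dimethoxyquinolin-5-yl)ethan-1-one F7. Condensation with pyrrolidine (TiCl4, toluene) should give the enamine 5,5'-[1-(pyrrolidin-1-yl)ethene-1,2-diyl]bis(7,8-dimethoxyquinoline) F8. F8 should add to 10 at room temperature in dioxane, and loss of N2 and pyrrolidine should give 12, where the route is rejoined at step 5.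

Further compounds
F1 | step 5 | 7,8-dimethoxy-5-(4,4,5,5-tetramethyl-1,3,2-dioxaborolan-2-yl)quinoline | COc1cc(B2OC(C)(C)C(C)(C)O2)c2cccnc2c1OC
F2 | step 5 | dimethyl 3,4-dibromo-1H-pyrrole-2,5-dicarboxylate | COC(=O)c1[nH]c(C(=O)OC)c(Br)c1Br
F3 | step 10 | (S)-2-methylhept-6-en-1-ol | OC[C@@H](C)CCCC=C
F4 | step 10 | N-(but-3-en-1-yl)-2-nitrobenzenesulfonamide | C=CCCNS(=O)(=O)c1ccccc1[N+](=O)[O-]
F5 | step 10 | (S)-N-(but-3-en-1-yl)-N-(2-methylhept-6-en-1-yl)-2-nitrobenzenesulfonamide | C=CCCN(C[C@@H](C)CCCC=C)S(=O)(=O)c1ccccc1[N+](=O)[O-]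
F6 | step 10 | (S)-3-methyl-1-[(2-nitrophenyl)sulfonyl]-1,2,3,4,5,6,9,10-octahydroazecine | C[C@H]1CCCC=CCCN(C1)S(=O)(=O)c2ccccc2[N+](=O)[O-]
F7 | step 4 | 1,2-bis(7,8-dimethoxyquinolin-5-yl)ethan-1-one | O=C(Cc1cc(OC)c(OC)c2ncccc12)c3cc(OC)c(OC)c4ncccc34
F8 | step 4 | 5,5'-[1-(pyrrolidin-1-yl)ethene-1,2-diyl]bis(7,8-dimethoxyquinoline) | C(=C(N1CCCC1)c2cc(OC)c(OC)c3ncccc23)c4cc(OC)c(OC)c5ncccc45
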